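Retrosynthesis: the two outer aryl C–CH2 bonds (free ring carbon of each butyrylphloroglucinol ring B to the CH2 on C6 of each acetylfilicinic acid ring A) are cut together first, then the central ring B–CH2–ring B bridge, then the aryl–butanoyl bond of ring B and the three ring C–CH3 bonds of ring A.
Enabling feature: each outer bridge carbon hangs on C6 of ring A, between the C1 and C5 carbonyl/enol carbons. At the methyl oxidation level it is therefore the C6–CH3 of 2-acetyl-4,4,6-trimethylcyclohexane-1,3,5-trione, whose C6–H/CH3 pair can lose two hydrogens to give an exocyclic C6=CH2 acceptor. The A–B–B–A symmetry makes the donor a bis(butyrylphloroglucinyl)methane in which every ring B keeps exactly one unsubstituted carbon, set between two OH groups.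
Forward: Friedel–Crafts butanoylation of phloroglucinol, B–B joining through one formaldehyde carbon, separate dearomatising C-trimethylation of 2,4,6-trihydroxyacetophenone to the ring A building block, then A–B bond formation at both ends in one oxidative operation.
No ring is built at any stage: the two rings B and the two rings A all derive from purchased phloroglucinols.
Stereochemistry: the target has no stereocentre and no stereogenic double bond, so nothing is set.

Key step: step 4

Remark on the chemistry: the polyketone rings are written in the enol tautomers of the target structure, and tautomers are treated as one compound.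

Step 1
Reactants: 1 phloroglucinol (anhydrous); 2 butanoyl chloride
Product: 3 butyrylphloroglucinol, 1-(2,4,6-trihydroxyphenyl)butan-1-one
Conditions: AlCl3 (4 equiv), PhNO2/CH2Cl2, 0 °C → 45 °C; ice/2 M HCl
Reagents that add atoms: butanoyl chloride 2, CCCC(=O)Cl
Why: Friedel–Crafts C-acylation of the very electron-rich phloroglucinol ring should stop after one acyl group, because the chelated aryl ketone–AlCl3 complex is deactivated toward a second acylation; no stereocentre is formed.

Step 2
Reactants: 3 butyrylphloroglucinol (4 equiv, the excess to be recovered); 4 formaldehyde (37% aqueous, 1 equiv)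
Product: 7 bis(3-butanoyl-2,4,6-trihydroxyphenyl)methane, via hydroxymethyl adduct 5 (not isolated), via o-quinone methide 6 (not isolated)
Conditions: 1% aq. KOH, 0 °C → rt, short reaction time; then 2 M HCl
Reagents that add atoms: formaldehyde 4, C=O
Why: Lederer–Manasse hydroxymethylation of the phenolate of 3 at one of its two equivalent free ring carbons should give 5, which loses hydroxide to the o-quinone methide 6 that a second phenolate of 3 captures by conjugate addition (the classical formaldehyde bridging of acylphloroglucinols), while limiting formaldehyde and a twofold excess of 3 should hold the chain at the dimer; no stereocentre is formed.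

Step 3
Reactants: 8 2,4,6-trihydroxyacetophenone; 9 iodomethane (3 equiv)
Product: 10 2-acetyl-4,4,6-trimethylcyclohexane-1,3,5-trione (drawn as the dienol 2-acetyl-3,5-dihydroxy-4,6,6-trimethylcyclohexa-2,4-dien-1-one)
Conditions: NaOMe (3 equiv), MeI (3 equiv), MeOH, 0 °C → rt; 1 M HCl work-up
Reagents that add atoms: iodomethane 9, CI
Why: three successive SN2 C-alkylations of the ambident phloroglucinolate at its two unsubstituted ring carbons (the known dearomatising methylation of acylphloroglucinols in a protic solvent that favours C- over O-attack) should converge on the one 4,4,6-trimethyl triketone whatever the order of alkylation, and its only sp3 C–H carbon (C6) is stereolabile through the enol, so no configuration has to be set.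

Step 4
Reactants: 7 bis(3-butanoyl-2,4,6-trihydroxyphenyl)methane (1 equiv); 10 2-acetyl-4,4,6-trimethylcyclohexane-1,3,5-trione (3 equiv, two molecules are incorporated)
Product: 14 dryocrassin ABBA, via TEMPO alkoxyamine 11 (not isolated), via enetrione 12 (not isolated), via mono-coupled adduct 13 (not isolated)
Conditions: TEMPO (2.4 equiv), Ag2O (1.2 equiv), each added in four portions, THF, 0 °C → rt, dark; Celite filtration, 0.5 M HCl wash
Reagents that add atoms: none
Why: Proposed new method: Ag2O should take one electron from the enol(ate) of 10 to leave a C6-centred radical flanked by the C1 and C5 carbonyls, TEMPO intercepts this radical as the alkoxyamine 11, and 11 eliminates TEMPO-H across the C6–CH3 bond to unveil the exocyclic C6=CH2 of enetrione 12; the lone unsubstituted carbon of each ring B of 7, flanked by two OH groups, then attacks the methylene carbon of 12 in a vinylogous Michael (Friedel–Crafts-type) addition, and proton shifts return the aromatic ring and the enol form of the triketone, first in 13 and after a second round in 14. Each half has precedent on its own, namely the TEMPO/Ag2O dehydrogenation of 6-alkyl-2-acyl-4,4-dimethylcyclohexane-1,3,5-triones, so far intercepted in the same flask only by alkenes in hetero-Diels–Alder cycloadditions, and the Michael addition of acylphloroglucinols to alkylidene triketones made by Knoevenagel condensation of aldehydes, but capture of the oxidatively generated enetrione by an arene carbon, twice on one bis-arene, has not been shown. No ring closes and no stereocentre remains, since the racemic C6 centre of 11 is erased in the elimination. The oxidant must select 10 over the phenols and the doubly benzylic central CH2 of 7 and over the new ArCH2 bridges of 13 and 14, which should follow from 10 being the most acidic, fully enolised and least hindered C–H donor, from the acyl-deactivated and hydrogen-bonded phenols of 7, and from keeping the oxidant limiting with respect to 10 so that unreacted 10 is always present as the preferred substrate. The arene must also win over O-attack and over self-capture of 12, which is plausible because O-adducts and adducts through the quaternising C6 of another 10 can revert by retro-Michael cleavage whereas the aryl adduct is locked by rearomatisation, and because 7 offers exactly one nucleophilic carbon per ring so that the chain ends at the four-ring stage. Neutral aprotic conditions free of formaldehyde and of soluble base should keep the methylene bridges from scrambling.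

Compound list
1 | phloroglucinol (benzene-1,3,5-triol) | Oc1cc(O)cc(O)c1 | starting material
2 | butanoyl chloride | CCCC(=O)Cl | starting material
3 | butyrylphloroglucinol, 1-(2,4,6-trihydroxyphenyl)butan-1-one | CCCC(=O)c1c(O)cc(O)cc1O | intermediate
4 | formaldehyde (37% aqueous) | C=O | starting material
5 | hydroxymethyl adduct, 1-[2,4,6-trihydroxy-3-(hydroxymethyl)phenyl]butan-1-one | CCCC(=O)c1c(O)cc(O)c(CO)c1O | intermediate
6 | o-quinone methide, 2-butanoyl-3,5-dihydroxy-6-methylidenecyclohexa-2,4-dien-1-one | C=C1C(=O)C(C(=O)CCC)=C(O)C=C1O | intermediate
7 | bis(3-butanoyl-2,4,6-trihydroxyphenyl)methane (ring B–CH2–ring B core) | CCCC(=O)c1c(O)cc(O)c(Cc2c(O)cc(O)c(C(=O)CCC)c2O)c1O | intermediate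
8 | 2,4,6-trihydroxyacetophenone | CC(=O)c1c(O)cc(O)cc1O | starting material
9 | iodomethane | CI | starting material
10 | 2-acetyl-4,4,6-trimethylcyclohexane-1,3,5-trione (dienol form) | CC1=C(O)C(C)(C)C(=O)C(C(C)=O)=C1O | intermediate
11 | TEMPO alkoxyamine, racemic 2-acetyl-3-hydroxy-4,4,6-trimethyl-6-[(2,2,6,6-tetramethylpiperidin-1-yl)oxy]cyclohex-2-ene-1,5-dione | CC(=O)C1=C(O)C(C)(C)C(=O)C(C)(ON2C(C)(C)CCCC2(C)C)C1=O | intermediate
12 | enetrione, 2-acetyl-4,4-dimethyl-6-methylidenecyclohexane-1,3,5-trione (mono-enol form) | C=C1C(=O)C(C)(C)C(=O)C(C(C)=O)=C1O | intermediate
13 | mono-coupled adduct (A–B–B), 7 carrying one (5-acetyl-2,6-dihydroxy-3,3-dimethyl-4-oxocyclohexa-1,5-dien-1-yl)methyl group on the free carbon of one ring B | CCCC(=O)c1c(O)c(CC2=C(O)C(C)(C)C(=O)C(C(C)=O)=C2O)c(O)c(Cc2c(O)cc(O)c(C(=O)CCC)c2O)c1O | intermediate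
14 | dryocrassin ABBA, bis{3-butanoyl-5-[(5-acetyl-2,6-dihydroxy-3,3-dimethyl-4-oxocyclohexa-1,5-dien-1-yl)methyl]-2,4,6-trihydroxyphenyl}methane | CCCC(=O)c1c(O)c(CC2=C(O)C(C)(C)C(=O)C(C(C)=O)=C2O)c(O)c(Cc2c(O)c(CC3=C(O)C(C)(C)C(=O)C(C(C)=O)=C3O)c(O)c(C(=O)CCC)c2O)c1O | target

Total step count: 4. Longest linear sequence: 3 steps (steps 1, 2 and 4 from phloroglucinol); the ring A branch is 2 steps (steps 3 and 4).

Steps most likely to fail

Step 4 (new method).
- Three things may go wrong. The oxidant may attack the wrong site: the phenols or the doubly benzylic central CH2 of 7, or a second dehydrogenation of the freshly made ArCH2 bridges. The enetrione may be lost to self-capture before the arene adds. The sequence may stall after the first coupling.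
- The fallback uses known chemistry and moves the bridge carbon from the C6 methyl group to formaldehyde. It sets out from 8, which is C-dimethylated with two equivalents of 9 (NaOMe, MeOH) to acetylfilicinic acid F1.
- F1 (a little over 2 equiv) and 7 are then co-condensed with formaldehyde 4 in 1% aq. KOH at 0 °C and acidified, the classical mixed methylene bridging of a filicinic acid with an acylphloroglucinol.
- Knoevenagel condensation of F1 with 4 gives the same enetrione, so the route is rejoined at 12 and runs on through 13 to 14 without any oxidant.
- The cost is statistical bridging between two filicinic rings and base-induced bridge exchange, which is why this stays the fallback.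

Step 2.
- The bridging may run past the dimer, because the product still has one nucleophilic carbon per ring, and hydroxymethyl material may build up.
- The fallback sets out from 3 and fixes the bridge carbon on one ring in a separate stoichiometric step. 3 is aminomethylated once with N,N-dimethylmethyleneiminium iodide (limiting, MeCN, 0 °C) to the Mannich base 1-{3-[(dimethylamino)methyl]-2,4,6-trihydroxyphenyl}butan-1-one F2.
- Purified F2 is warmed with an excess of 3 in dioxane at 80–100 °C. Thermal loss of dimethylamine releases the o-quinone methide slowly and in low concentration, so the route is rejoined at 6, which 3 captures to give 7.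
- Free formaldehyde is never present together with 7. Phenolic Mannich bases are established o-quinone methide precursors for C-benzylation.

Step 3.
- The three alkylations may spread statistically (stopping at two, running on to four), O-methylation may compete, and the products are of similar polarity.
- The fallback sets out from iodomethane 9 and brings the C6 methyl group in with the arene instead of with 8. Purchased 2,4,6-trihydroxytoluene F3 is C-acetylated (acetyl chloride, AlCl3, PhNO2/CH2Cl2) to 3-methyl-2,4,6-trihydroxyacetophenone F4.
- F4 then needs only two C-alkylations with 9 (NaOMe, 2 equiv, MeOH). Both possible orders again converge, and the route is rejoined at 10.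

Further compounds
F1 | step 4 | acetylfilicinic acid, 2-acetyl-4,4-dimethylcyclohexane-1,3,5-trione (dienol form) | CC(=O)C1=C(O)C=C(O)C(C)(C)C1=O
F2 | step 2 | 1-{3-[(dimethylamino)methyl]-2,4,6-trihydroxyphenyl}butan-1-one | CCCC(=O)c1c(O)cc(O)c(CN(C)C)c1O
F3 | step 3 | 2,4,6-trihydroxytoluene (2-methylbenzene-1,3,5-triol), purchased | Cc1c(O)cc(O)cc1O
F4 | step 3 | 3-methyl-2,4,6-trihydroxyacetophenone, 1-(2,4,6-trihydroxy-3-methylphenyl)ethan-1-one | CC(=O)c1c(O)cc(O)c(C)c1O
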